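**Retrosynthetic overview**

1. Locants (target numbering): pyran O1–C2(H)–C3(CH3)–C4(H, isobutyl)–C4a–C8a; cyclopentane C2–C3–Ca–Cb–C1′ (spiro); cyclohexene C1′–C2′=C3′(isopropyl)–C4′–C5′–C6′(CH3). The last events are BCl3 demethylation and Rieche bis-formylation of a 5,7-dimethoxychroman, whose C2–H and C4–H come from silane reduction of a C2 hemiketal carrying an exocyclic C4 alkene.
2. Key disconnection: that hemiketal should arise by an AlMe3-triggered methylative semipinacol from a dispiro cyclopentanone in which O1 still sits on C3. The five-membered dihydrofuran ring (O1, C3, C4, C4a, C8a) is enlarged to the six-membered pyran (O1, C2, C3, C4, C4a, C8a) as CH3 moves from C2 to C3 and O1 from C3 to C2.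
3. Enabling feature: O1 is bound to the quaternary, allylic C3 directly beside the C2 carbonyl and stays tied to C3 through C8a–C4a–C4, so the expelled phenoxide can only return to C2.
4. The dispiro ketone comes from the alpha-bromo spiro ketone and 1-(2-hydroxy-4,6-dimethoxyphenyl)-3-methylbutan-1-one (O-alkylation, intramolecular aldol, dehydration). The spiro[4.5]decenone comes from (R)-pulegone and cyclobutanone by aldol addition, enol triflate reduction and a vinylogous semipinacol ring expansion that sets C1′ from C6′.
5. Ring order: cyclohexene (chiral pool) → cyclopentanone (four- to five-membered) → dihydrobenzofuran → pyran (five- to six-membered, key step).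

Key step: step 9

**Route**

Step 1
Reactants: 1 3,5-dimethoxyphenol; 2 3-methylbutanoyl chloride
Product: 3 1-(2-hydroxy-4,6-dimethoxyphenyl)-3-methylbutan-1-one
Conditions: BF3·OEt2, 70 °C; aqueous work-up
Reagents that add atoms: none
Why: BF3-mediated Friedel–Crafts acylation/Fries shift should place the acyl group ortho to the free hydroxyl of 1 (chelated product), the usual access to 2-hydroxy-4,6-dimethoxyaryl ketones; no stereocentre is formed.

Step 2
Reactants: 4 (R)-(+)-pulegone; 5 cyclobutanone
Product: 6 (5R)-6-(1-hydroxycyclobutyl)-5-methyl-2-(propan-2-ylidene)cyclohexan-1-one (both C6 epimers)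
Conditions: LiN(iPr)2, THF, −78 °C; then 5, −78 °C; AcOH quench
Reagents that add atoms: none
Why: Kinetic deprotonation of the enone at the saturated alpha′ carbon (C1′) and directed aldol addition to the strained, strongly electrophilic cyclobutanone should give the beta-hydroxy ketone; the new C1′ centre is erased in step 3 and C6′ comes unchanged from 4.

Step 3
Reactants: 6 aldol adduct
Product: 7 (3R)-2-(1-hydroxycyclobutyl)-3-methyl-6-(propan-2-ylidene)cyclohex-1-en-1-yl trifluoromethanesulfonate
Conditions: KN(SiMe3)2 (2.2 equiv), THF, −78 °C; PhNTf2, −78 → −30 °C; AcOH quench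
Reagents that add atoms: N-phenylbis(trifluoromethanesulfonimide) (O=S(=O)(N(c1ccccc1)S(=O)(=O)C(F)(F)F)C(F)(F)F)
Why: The potassium aldolate should be deprotonated a second time at C1′ (the alkoxide–enolate dianion can undergo neither retro-aldol cleavage nor beta-elimination) and the cross-conjugated dienolate is O-sulfonylated by PhNTf2 (enol triflate formation).

Step 4
Reactants: 7 dienyl triflate
Product: 8 1-[(6R)-6-methyl-3-(propan-2-ylidene)cyclohex-1-en-1-yl]cyclobutan-1-ol
Conditions: Pd(OAc)2 (5 mol %), PPh3, HCO2H, nBu3N, DMF, 60 °C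
Reagents that add atoms: none
Why: Pd-catalysed formate reduction of an alkenyl triflate should replace OSO2CF3 by H and leave the 1,3-diene and the tertiary cyclobutanol untouched.

Step 5
Reactants: 8 dienyl cyclobutanol
Product: 9 (5R,10R)-10-methyl-7-(propan-2-yl)spiro[4.5]dec-6-en-1-one
Conditions: TsOH·H2O (10 mol %), CH2Cl2, 0 → 25 °C
Reagents that add atoms: none
Why: Protonation of the diene at its CMe2 terminus gives the C1′–C2′–C3′ allyl cation and a cyclobutane CH2 (Cb) shifts to C1′ (acid-catalysed vinylogous semipinacol ring expansion of a 1-alkenylcyclobutanol); the shift should occur anti to the pseudoaxial C6′ methyl (allylic strain), which sets C1′ with the carbonyl carbon cis and Cb trans to that methyl.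

Step 6
Reactants: 9 spiro ketone
Product: 10 (5R,10R)-2-bromo-10-methyl-7-(propan-2-yl)spiro[4.5]dec-6-en-1-one (both C2 epimers)
Conditions: LiN(SiMe3)2, THF, −78 °C; then N-bromosuccinimide, −78 °C; AcOH quench
Reagents that add atoms: N-bromosuccinimide (O=C1CCC(=O)N1Br)
Why: C3 (target numbering) is the only enolisable position because C1′ is quaternary, so the lithium enolate should be brominated regiospecifically at −78 °C without touching the trisubstituted alkene; the C3 configuration is irrelevant.

Step 7
Reactants: 10 bromo ketone; 3 hydroxyaryl ketone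
Product: 11 (5R,10R)-2-[3,5-dimethoxy-2-(3-methylbutanoyl)phenoxy]-10-methyl-7-(propan-2-yl)spiro[4.5]dec-6-en-1-one (both C2 epimers)
Conditions: K2CO3, DMF, 25 °C
Reagents that add atoms: none
Why: SN2 displacement of the alpha-bromo ketone by the potassium phenoxide of 3 (Williamson etherification, first stage of a Rap–Stoermer benzofuran synthesis); the C3 centre stays enolisable.

Step 8
Reactants: 11 alpha-aryloxy ketone
Product: 13 dispiro ketone (4,6-dimethoxy-3-(2-methylpropylidene)-2,3-dihydro-1-benzofuran spiro-fused at its C2 to C2 of the cyclopentanone of 9; O1 syn to C6′), via aldol tertiary alcohol 12 (not isolated)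
Conditions: LiN(SiMe3)2, THF, −78 → 0 °C; then MsCl, Et3N, 0 → 25 °C
Reagents that add atoms: none
Why: The enolate at C3 should add to the ortho acyl group (intramolecular aldol, 5-exo-trig, second stage of the Rap–Stoermer sequence) on its face remote from the C6′ side, which leaves O1 syn to C6′ at the new quaternary C3, and the tertiary benzylic mesylate then eliminates towards the isobutyl CH2, the only beta-hydrogens available.

Step 9
Reactants: 13 dispiro ketone
Product: 15 hemiketal (5,7-dimethoxy-3-methyl-4-(2-methylpropylidene)chroman-2-ol cis-fused at C2–C3 to the spiro cyclopentane), via C2 methyl carbinol 14 (not isolated)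
Conditions: AlMe3 (4 equiv), PhMe/CH2Cl2, −78 → 25 °C; then 1 M HCl
Reagents that add atoms: trimethylaluminium (C[Al](C)C)
Why: Proposed new method: AlMe3 should add CH3 to the C2 carbonyl from the face anti to the C3–O1 bond (Felkin–Anh; the other face is also screened by the C6′ methyl), and the resulting dimethylaluminium alkoxide then pushes this CH3 across to C3 antiperiplanar to the departing O1, whose bond to the tertiary, allylic C3 is weakened by aluminium coordination; the closest known reactions are the semipinacol rearrangement of 2,3-epoxy alcohol derivatives and the organoaluminium-promoted Tsuchihashi–Suzuki 1,2-shift of beta-aluminoxy sulfonates, here with an allylic aryl ether oxygen as nucleofuge. The aluminium phenoxide released at C8a adds to the new C2 ketone (6-exo-trig hemiketalisation), so the five-membered ring O1–C3–C4–C4a–C8a is enlarged to the six-membered ring O1–C2–C3–C4–C4a–C8a. C3 is set by the stereospecific suprafacial methyl shift with inversion at C3, which places C4 and O1 on the same face and the CH3 opposite, while the hemiketal centre C2 can only close cis-fused. The step needs methyl rather than C1′ migration and ionisation only after C-methylation: the ring bond C2–C1′ is gauche to C3–O1 and its shift would create a spiro-cyclobutane, and before methyl addition the alpha-keto position disfavours heterolysis of C3–O1.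

Step 10
Reactants: 15 hemiketal
Product: 17 5,7-dimethoxy chroman (target skeleton without the two formyl groups; C2–H C3–CH3 C4–H all cis), via 4-alkylidene chroman 16 (not isolated)
Conditions: Et3SiH (6 equiv), BF3·OEt2 (2 equiv), CH2Cl2, −78 → −40 °C; then CF3CO2H (3 equiv), −40 → −20 °C
Reagents that add atoms: none
Why: Ionic hydrogenation: the C2 oxocarbenium ion should take hydride on the face anti to C6′ (only this gives the cis-fused pyran), then the electron-rich trialkoxystyrene is protonated and the C4 benzylic cation takes hydride from the convex face bearing the C3 methyl, giving C2–H, C3–CH3 and C4–H all cis, while the isolated trisubstituted C2′=C3′ alkene should not be protonated under these conditions.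

Step 11
Reactants: 17 dimethoxy chroman
Product: 18 5,7-di-O-methyl ether of the target (6,8-dicarbaldehyde)
Conditions: Cl2CHOCH3 (5 equiv), TiCl4 (5 equiv), CH2Cl2, −78 → 0 °C; then H2O
Reagents that add atoms: dichloromethyl methyl ether (COC(Cl)Cl); water (O)
Why: Rieche formylation of the trialkoxybenzene at its two free positions C6 and C8; no stereocentre is affected.

Step 12
Reactants: 18 dialdehyde dimethyl ether
Product: 19 target (CNP0121396.1)
Conditions: BCl3 (5 equiv), CH2Cl2, −78 → 0 °C; then H2O
Reagents that add atoms: none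
Why: BCl3 should cleave the two methyl ethers, each ortho to a formyl group (chelation-assisted demethylation), while the secondary alkyl aryl ether O1–C2 is retained.

**Compound list**

1 | 3,5-dimethoxyphenol | COc1cc(O)cc(OC)c1 | starting material
2 | 3-methylbutanoyl chloride | CC(C)CC(Cl)=O | starting material
3 | 1-(2-hydroxy-4,6-dimethoxyphenyl)-3-methylbutan-1-one | CC(C)CC(=O)c1c(O)cc(OC)cc1OC | intermediate
4 | (R)-(+)-pulegone | CC(C)=C1CC[C@@H](C)CC1=O | starting material
5 | cyclobutanone | O=C1CCC1 | starting material
6 | (5R)-6-(1-hydroxycyclobutyl)-5-methyl-2-(propan-2-ylidene)cyclohexan-1-one (both C6 epimers) | CC(C)=C1CC[C@@H](C)C(C1=O)C1(O)CCC1 | intermediate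
7 | (3R)-2-(1-hydroxycyclobutyl)-3-methyl-6-(propan-2-ylidene)cyclohex-1-en-1-yl trifluoromethanesulfonate | CC(C)=C1CC[C@@H](C)C(=C1OS(=O)(=O)C(F)(F)F)C1(O)CCC1 | intermediate
8 | 1-[(6R)-6-methyl-3-(propan-2-ylidene)cyclohex-1-en-1-yl]cyclobutan-1-ol | CC(C)=C1CC[C@@H](C)C(=C1)C1(O)CCC1 | intermediate
9 | (5R,10R)-10-methyl-7-(propan-2-yl)spiro[4.5]dec-6-en-1-one | O=C2CCC[C@@]21C=C(C(C)C)CC[C@H]1C | intermediate
10 | (5R,10R)-2-bromo-10-methyl-7-(propan-2-yl)spiro[4.5]dec-6-en-1-one (both C2 epimers) | O=C2C(Br)CC[C@@]21C=C(C(C)C)CC[C@H]1C | intermediate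
11 | 2-[3,5-dimethoxy-2-(3-methylbutanoyl)phenoxy] derivative of 9 (both C2 epimers) | O=C2C(Oc3cc(OC)cc(OC)c3C(=O)CC(C)C)CC[C@@]21C=C(C(C)C)CC[C@H]1C | intermediate
12 | 3-hydroxy-4,6-dimethoxy-3-(2-methylpropyl)-2,3-dihydro-1-benzofuran spiro-fused at its C2 to C2 of the cyclopentanone of 9 (O1 syn to C6′) | O=C2[C@]4(Oc3cc(OC)cc(OC)c3C4(O)CC(C)C)CC[C@@]21C=C(C(C)C)CC[C@H]1C | intermediate
13 | 4,6-dimethoxy-3-(2-methylpropylidene)-2,3-dihydro-1-benzofuran spiro-fused at its C2 to C2 of the cyclopentanone of 9 (O1 syn to C6′) | O=C2[C@]4(Oc3cc(OC)cc(OC)c3C4=CC(C)C)CC[C@@]21C=C(C(C)C)CC[C@H]1C | intermediate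
14 | C2 methyl carbinol of 13 (CH3 trans to O1) | C[C@@]2(O)[C@]4(Oc3cc(OC)cc(OC)c3C4=CC(C)C)CC[C@@]21C=C(C(C)C)CC[C@H]1C | intermediate
15 | 5,7-dimethoxy-3-methyl-4-(2-methylpropylidene)chroman-2-ol, cis-fused at C2–C3 to the spiro cyclopentane (ring-expanded hemiketal) | CC(C)C=C1c2c(OC)cc(OC)cc2O[C@]2(O)[C@@]1(C)CC[C@@]21C=C(C(C)C)CC[C@H]1C | intermediate
16 | 15 with H in place of the C2 hydroxyl (4-alkylidene chroman) | CC(C)C=C1c2c(OC)cc(OC)cc2O[C@@H]2[C@@]1(C)CC[C@@]21C=C(C(C)C)CC[C@H]1C | intermediate
17 | 5,7-di-O-methyl-6,8-dideformyl derivative of the target | CC(C)C[C@H]1c2c(OC)cc(OC)cc2O[C@@H]2[C@@]1(C)CC[C@@]21C=C(C(C)C)CC[C@H]1C | intermediate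
18 | 5,7-di-O-methyl ether of the target | CC(C)C[C@H]1c2c(OC)c(C=O)c(OC)c(C=O)c2O[C@@H]2[C@@]1(C)CC[C@@]21C=C(C(C)C)CC[C@H]1C | intermediate
19 | target CNP0121396.1 | CC(C)C[C@H]1c2c(O)c(C=O)c(O)c(C=O)c2O[C@@H]2[C@@]1(C)CC[C@@]21C=C(C(C)C)CC[C@H]1C | target

**Totals**

Total steps: 12. Longest linear sequence: 11 steps (4 to 19, steps 2–12).

**Steps most likely to fail**

Step 9 (Proposed new method). Three processes could defeat it: premature aluminium-assisted heterolysis of the allylic C3–O1 bond followed by methyl transfer from aluminium to the allyl cation or proton loss; methyl addition to the wrong carbonyl face, which removes the antiperiplanar alignment needed for the shift; and further methylation of the aluminium hemiketalate. The fallback uses known chemistry, sets out from 9 and returns at 17. Aldol condensation of 9 with 3-methylbutanal (LiN(iPr)2; then MsCl, Et3N, DBU) should give the (E)-enone F1. Acid-catalysed Friedel–Crafts conjugate addition of 1 to F1 followed by cyclodehydration (BF3·OEt2, then TsOH) should give the 4H-chromene F2 with the enol ether at C2=C3, the C4 epimers being separated. Simmons–Smith cyclopropanation (ZnEt2, CH2I2) of this enol ether on the face anti to C6′ should give the cyclopropane F3. Treatment with CF3CO2H/Et3SiH then opens the alkoxycyclopropane by protonolysis, which delivers the C3 methyl and the C2 oxocarbenium ion, and the silane reduces the latter to give 17.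

Step 3. Failure could come from competing gamma-deprotonation at the isopropylidene methyl or at C4′, retro-aldol loss of cyclobutanone before the second deprotonation, or sulfonylation of the alkoxide. The fallback sets out from 6 and returns at 8: condensation with 2,4,6-tri(propan-2-yl)benzenesulfonohydrazide should give the hydrazone F4, and a Shapiro reaction (nBuLi, 3 equiv, THF, −78 → 0 °C; then H2O) removes the only sp3 alpha-hydrogen (C1′–H) and should deliver diene 8 directly.

Step 11. Failure could come from incomplete second formylation of the deactivated mono-aldehyde, or from hydrochlorination or migration of the C2′=C3′ double bond under TiCl4/HCl. The fallback sets out from 17 and returns at 19: nucleophilic demethylation (NaSEt, DMF, 140 °C) should give the diphenol F5, and Vilsmeier–Haack double formylation of the free phloroglucinol-type ring (POCl3, DMF; aqueous NaOAc hydrolysis) should give 19 without strong Lewis acid.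

**Further compounds**

F1 | step 9 | (5R,10R)-10-methyl-2-(3-methylbutylidene)-7-(propan-2-yl)spiro[4.5]dec-6-en-1-one (E) | O=C2C(=CCC(C)C)CC[C@@]21C=C(C(C)C)CC[C@H]1C
F2 | step 9 | 5,7-dimethoxy-4-(2-methylpropyl)-4H-chromene fused at C2=C3 to the spiro cyclopentene (C4 as in the target) | CC(C)C[C@H]1c2c(OC)cc(OC)cc2OC3=C1CC[C@@]34C=C(C(C)C)CC[C@H]4C
F3 | step 9 | F2 with a CH2 bridging C2 and C3 on the face anti to C6′ (alkoxycyclopropane) | CC(C)C[C@H]1c2c(OC)cc(OC)cc2O[C@@]35C[C@]15CC[C@@]34C=C(C(C)C)CC[C@H]4C
F4 | step 3 | 2,4,6-tri(propan-2-yl)benzenesulfonylhydrazone of 6 | CC(C)=C1CC[C@@H](C)C(C1=NNS(=O)(=O)c2c(C(C)C)cc(C(C)C)cc2C(C)C)C3(O)CCC3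
F5 | step 11 | 5,7-dihydroxy analogue of 17 | CC(C)C[C@H]1c2c(O)cc(O)cc2O[C@@H]2[C@@]1(C)CC[C@@]21C=C(C(C)C)CC[C@H]1C
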